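**Retrosynthetic overview**

1. Target ⇐ bicyclic dienone 18. Δ7/C17 comes from methylation of the enol triflate of an 8-ketone, the 2α,3α-diol from α-face OsO4 on a Δ2 olefin, and 5-H and 9-H from axial protonations of ring-B enol(ate)s.
2. 18 ⇐ one-pot (3+3) annulation that closes ring A by making C1–C2 and C4–C5: γ-iodo enone 12 (ring B with side chain) + prenal diacetate 14.
3. Enabling feature: in ring A (C1–C5, C10) the C2–C3–C4 unit with the C4 gem-dimethyl group is the skeleton of 3-methylbut-2-enal, an allyl 1,3-dielectrophile at C2 and C4. C1 and C5 both sit on quaternary C10 of ring B, where a C8 carbonyl with a Δ6 double bond makes C5 the γ-carbon of a dienolate and C1 can be carried as a neopentylic C–Zn bond.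
4. 12 ⇐ TMSI opening of cyclopropyl enone 10 (a temporary three-membered ring that brings in C1 and fixes C10) ⇐ CBS reduction and directed Simmons–Smith on enone 6 ⇐ Negishi coupling of iodoenone 5 with the citronellate-derived zinc reagent (C13 from the chiral pool).
5. Ring order: ring B (bought) → temporary cyclopropane → ring A (key step, C5 left trigonal) → ring fusion and C9 set by protonation.

Key step: step 9

Assumption: methyl (S)-citronellate (1), 2-iodo-3-methylcyclohex-2-en-1-one (5) and 3-methylbut-2-enal (13) are taken as purchasable; positions are cited with the usual labdane numbers (C1–C20).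

Step 1
Reactants: 1 methyl (3S)-3,7-dimethyloct-6-enoate
Product: 2 (4S)-6-methoxy-4-methyl-6-oxohexanoic acid
Conditions: RuCl3·xH2O (2 mol%), NaIO4, MeCN/EtOAc/H2O, rt
Reagents that add atoms: sodium periodate [Na+].[O-]I(=O)(=O)=O; water O
Why: Ruthenium tetroxide (RuCl3/NaIO4) oxidative cleavage of the trisubstituted olefin should give the acid directly, the C13 stereocentre from the chiral pool being remote from the reaction site.

Step 2
Reactants: 2 (4S)-6-methoxy-4-methyl-6-oxohexanoic acid
Product: 3 methyl (3R)-5-iodo-3-methylpentanoate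
Conditions: PhI(OAc)2, I2, DCE, visible light, 70 °C
Reagents that add atoms: iodine II
Why: Photochemical iododecarboxylation with PhI(OAc)2/I2 (Suárez modification of the Hunsdiecker reaction, via an acyl hypoiodite and a primary alkyl radical) should shorten the chain by one carbon and install the primary iodide.

Step 3
Reactants: 3 methyl (3R)-5-iodo-3-methylpentanoate; 5 2-iodo-3-methylcyclohex-2-en-1-one
Product: 6 methyl (3S)-3-methyl-5-(2-methyl-6-oxocyclohex-1-en-1-yl)pentanoate, via alkylzinc iodide 4 (not isolated)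
Conditions: Zn dust, LiCl, THF, 40 °C; then 5, Pd(OAc)2 (2 mol%), SPhos (4 mol%), THF, rt
Reagents that add atoms: none
Why: LiCl-assisted zinc insertion gives an ester-tolerant alkylzinc iodide that should undergo Negishi sp3–sp2 cross-coupling with the α-iodoenone, the standard route to 2-alkylcyclohex-2-enones.

Step 4
Reactants: 6 methyl (3S)-3-methyl-5-(2-methyl-6-oxocyclohex-1-en-1-yl)pentanoate
Product: 7 methyl (3S)-5-[(6R)-6-hydroxy-2-methylcyclohex-1-en-1-yl]-3-methylpentanoate
Conditions: (S)-Me-CBS (0.3 equiv), BH3·SMe2, THF, −30 °C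
Reagents that add atoms: none
Why: Corey–Bakshi–Shibata reduction is a reagent-controlled 1,2-reduction in which the α-substituted alkenyl arm acts as the large group, so the (S)-catalyst should give the (R)-carbinol.

Step 5
Reactants: 7 methyl (3S)-5-[(6R)-6-hydroxy-2-methylcyclohex-1-en-1-yl]-3-methylpentanoate
Product: 8 methyl (3S)-5-[(1S,2R,6R)-2-hydroxy-6-methylbicyclo[4.1.0]heptan-1-yl]-3-methylpentanoate
Conditions: Et2Zn, CH2I2, CH2Cl2, 0 °C → rt
Reagents that add atoms: diiodomethane ICI
Why: Hydroxyl-directed Simmons–Smith (Furukawa) cyclopropanation should deliver the methylene group to the olefin face syn to the zinc alkoxide, which sets the two quaternary cyclopropane carbons (C9 and C10 of the target, side chain and methyl cis, CH2 on the other face) from the carbinol centre.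

Step 6
Reactants: 8 methyl (3S)-5-[(1S,2R,6R)-2-hydroxy-6-methylbicyclo[4.1.0]heptan-1-yl]-3-methylpentanoate
Product: 10 methyl (3S)-3-methyl-5-[(1S,6R)-6-methyl-2-oxobicyclo[4.1.0]hept-3-en-1-yl]pentanoate, via cyclopropyl ketone 9 (not isolated)
Conditions: IBX (3.5 equiv), DMSO/PhF, 70 °C
Reagents that add atoms: none
Why: IBX should first oxidise the carbinol and then, at 70 °C, dehydrogenate the ketone (IBX dehydrogenation through the enol), which can only occur on the CH2–CH2 side because the other α-carbon is quaternary.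

Step 7
Reactants: 10 methyl (3S)-3-methyl-5-[(1S,6R)-6-methyl-2-oxobicyclo[4.1.0]hept-3-en-1-yl]pentanoate
Product: 12 methyl (3S)-5-[(6S)-6-(iodomethyl)-6-methyl-2-oxocyclohex-3-en-1-yl]-3-methylpentanoate (both epimers at ring C1), via silyl dienol ether 11 (not isolated)
Conditions: TMSCl, NaI, MeCN, −20 °C → 0 °C; aq. NaHCO3
Reagents that add atoms: sodium iodide [Na+].[I-]
Why: Iodotrimethylsilane made in situ opens cyclopropyl ketones by homo-conjugate attack of iodide at the CH2 carbon with cleavage of the exocyclic cyclopropane bond that overlaps with the carbonyl π-system, so C1 should appear as CH2I on the intact quaternary C10 while C9 is protonated unselectively on work-up (it is reset in step 11).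

Step 8
Reactants: 13 3-methylbut-2-enal
Product: 14 3-methylbut-2-ene-1,1-diyl diacetate
Conditions: Ac2O, FeCl3 (cat.), 0 °C → rt
Reagents that add atoms: acetic anhydride CC(=O)OC(C)=O
Why: Lewis-acid catalysed addition of acetic anhydride to an aldehyde (acylal formation) is a routine, atom-economic reaction.

Step 9
Reactants: 12 methyl (3S)-5-[(6S)-6-(iodomethyl)-6-methyl-2-oxocyclohex-3-en-1-yl]-3-methylpentanoate; 14 3-methylbut-2-ene-1,1-diyl diacetate
Product: 18 methyl (13S)-8-oxo-17-norlabda-2,5-dien-15-oate (10β-methyl; both C9 epimers), via alkylzinc iodide 15 (not isolated), via allylic acetate 16 (not isolated), via lithium dienolate 17 (not isolated)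
Conditions: Zn dust, LiCl, THF, 40 °C; then 14 (1.5 equiv), Pd2(dba)3 (2.5 mol%), P(2-furyl)3 (10 mol%), THF, 0 °C → rt; then LiHMDS (2.3 equiv), t-BuOH (0.3 equiv), −40 → 0 °C; then AcOH, −78 °C
Reagents that add atoms: none
Why: Proposed new method: LiCl-assisted zinc insertion turns the neopentylic iodide 12 into alkylzinc 15 (no β-hydrogen; the medium stays neutral so that the γ-iodo ketone cannot close back to a cyclopropane), Pd(0) ionises gem-diacetate 14 to a 1-acetoxy-3,3-dimethyl-π-allyl complex, and transmetalation/reductive elimination at the less hindered acetoxy-bearing terminus forms C1–C2 of allylic acetate 16 (closest known types: Pd-catalysed allylation of organozinc reagents and enal gem-diacetates as allyl electrophiles in Tsuji–Trost chemistry). The same catalyst re-ionises 16, which erases its acetate-bearing stereocentre (stereoconvergent), and once LiHMDS/t-BuOH has converted the enone into its extended dienolate the γ-carbon C5 attacks the gem-dimethyl terminus C4 (intramolecular Tsuji–Trost alkylation). Ring A closes as a six-membered ring by attack on the distal allyl terminus with C2=C3 ending endocyclic; attack at C2 would give a cyclobutane, attack through the dienolate α-carbon C7 an eight-membered ring, and attack through C9 would have to build three contiguous quaternary carbons (C4, C9, C10). No new stereocentre has to be controlled: excess base turns the product into dienolate 17 and kinetic C7-protonation gives the β,γ-enone 18 with C5 trigonal, so cis- and trans-fused products and both C9 epimers funnel into one constitution. The selectivity needed is regiochemical (C2 before C4 on the allyl unit, C5 rather than C7 or C9 on the dienolate) and is secured by the order of events (hard alkylzinc first, base only after the iodide is consumed) and by the ring-size and congestion arguments above.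

Step 10
Reactants: 18 methyl (13S)-8-oxo-17-norlabda-2,5-dien-15-oate
Product: 19 methyl (13S)-8-oxo-17-norlabda-2,6-dien-15-oate (5α-H, 10β-methyl; both C9 epimers)
Conditions: TsOH·H2O (5 mol%), CH2Cl2, 0 °C
Reagents that add atoms: none
Why: Acid-catalysed isomerisation of a β,γ- to an α,β-unsaturated ketone runs through the dienol, whose γ-protonation at C5 should occur axially on the α-face, anti to the axial C10 methyl and the 4β-methyl, giving the trans ring fusion under kinetic control.

Step 11
Reactants: 19 methyl (13S)-8-oxo-17-norlabda-2,6-dien-15-oate (C9 epimers)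
Product: 21 methyl (5α,9α,10β,13S)-8-oxo-17-norlabda-2,6-dien-15-oate, via lithium dienolate 20 (not isolated)
Conditions: LiHMDS (1.05 equiv), THF, −78 °C; then AcOH, −78 °C
Reagents that add atoms: none
Why: Kinetic α′-deprotonation of the enone and kinetic protonation of the cross-conjugated enolate, again axially from the α-face anti to the C10 methyl, should place the side chain equatorial (9α-H).

Step 12
Reactants: 21 methyl (5α,9α,10β,13S)-8-oxo-17-norlabda-2,6-dien-15-oate
Product: 22 methyl (13S)-2α,3α-dihydroxy-8-oxo-17-norlabd-6-en-15-oate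
Conditions: OsO4 (2 mol%), NMO, acetone/H2O, rt
Reagents that add atoms: osmium tetroxide O=[Os](=O)(=O)=O; N-methylmorpholine N-oxide C[N+]1([O-])CCOCC1; water O
Why: Upjohn dihydroxylation should take place at the isolated cis-disubstituted Δ2 olefin rather than at the electron-poor enone and from the α-face, opposite the axial C10 and 4β methyl groups, giving the 2α,3α-diol.

Step 13
Reactants: 22 methyl (13S)-2α,3α-dihydroxy-8-oxo-17-norlabd-6-en-15-oate
Product: 23 methyl (13S)-2α,3α-(isopropylidenedioxy)-8-oxo-17-norlabd-6-en-15-oate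
Conditions: 2,2-dimethoxypropane, PPTS (cat.), CH2Cl2, rt
Reagents that add atoms: 2,2-dimethoxypropane COC(C)(C)OC
Why: Acid-catalysed transketalisation with 2,2-dimethoxypropane protects the cis-diol as its acetonide.

Step 14
Reactants: 23 methyl (13S)-2α,3α-(isopropylidenedioxy)-8-oxo-17-norlabd-6-en-15-oate
Product: 25 methyl (13S)-2α,3α-(isopropylidenedioxy)-8-(trifluoromethanesulfonyloxy)-17-norlabd-7-en-15-oate, via lithium enolate 24 (not isolated)
Conditions: L-Selectride, THF, −78 °C; then PhNTf2, −78 → 0 °C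
Reagents that add atoms: N-phenylbis(trifluoromethanesulfonimide) O=S(=O)(N(c1ccccc1)S(=O)(=O)C(F)(F)F)C(F)(F)F
Why: Conjugate reduction with L-Selectride should generate the C7=C8 lithium enolate regiospecifically, which is trapped on oxygen by PhNTf2 without touching C5 or C9.

Step 15
Reactants: 25 methyl (13S)-2α,3α-(isopropylidenedioxy)-8-(trifluoromethanesulfonyloxy)-17-norlabd-7-en-15-oate
Product: 26 methyl (13S)-2α,3α-(isopropylidenedioxy)labd-7-en-15-oate
Conditions: MeZnCl, Pd(PPh3)4 (5 mol%), THF, 50 °C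
Reagents that add atoms: methylzinc chloride C[Zn]Cl
Why: Palladium-catalysed Negishi cross-coupling of the enol triflate with methylzinc chloride should install C17 and fix the Δ7 double bond with the ester untouched.

Step 16
Reactants: 26 methyl (13S)-2α,3α-(isopropylidenedioxy)labd-7-en-15-oate
Product: 27 methyl (13S)-2α,3α-dihydroxylabd-7-en-15-oate (CNP0574074.1)
Conditions: AcOH/H2O/THF (3:1:1), 45 °C
Reagents that add atoms: none
Why: Mild aqueous-acid hydrolysis of the acetonide should release the cis-diol without isomerising the trisubstituted olefin.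

**Compound list**

1 | methyl (3S)-3,7-dimethyloct-6-enoate (methyl (S)-citronellate) | COC(=O)C[C@@H](C)CCC=C(C)C | starting material
2 | (4S)-6-methoxy-4-methyl-6-oxohexanoic acid | COC(=O)C[C@@H](C)CCC(=O)O | intermediate
3 | methyl (3R)-5-iodo-3-methylpentanoate | COC(=O)C[C@@H](C)CCI | intermediate
4 | [(3R)-5-methoxy-3-methyl-5-oxopentyl]zinc iodide | COC(=O)C[C@@H](C)CC[Zn]I | intermediate
5 | 2-iodo-3-methylcyclohex-2-en-1-one | CC1=C(I)C(=O)CCC1 | starting material
6 | methyl (3S)-3-methyl-5-(2-methyl-6-oxocyclohex-1-en-1-yl)pentanoate | COC(=O)C[C@@H](C)CCC1=C(C)CCCC1=O | intermediate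
7 | methyl (3S)-5-[(6R)-6-hydroxy-2-methylcyclohex-1-en-1-yl]-3-methylpentanoate | COC(=O)C[C@@H](C)CCC1=C(C)CCC[C@H]1O | intermediate
8 | methyl (3S)-5-[(1S,2R,6R)-2-hydroxy-6-methylbicyclo[4.1.0]heptan-1-yl]-3-methylpentanoate (OH and cyclopropane CH2 on the same face) | COC(=O)C[C@@H](C)CC[C@]12C[C@@]1(C)CCC[C@H]2O | intermediate
9 | methyl (3S)-3-methyl-5-[(1S,6R)-6-methyl-2-oxobicyclo[4.1.0]heptan-1-yl]pentanoate | COC(=O)C[C@@H](C)CC[C@]12C[C@@]1(C)CCCC2=O | intermediate
10 | methyl (3S)-3-methyl-5-[(1S,6R)-6-methyl-2-oxobicyclo[4.1.0]hept-3-en-1-yl]pentanoate | COC(=O)C[C@@H](C)CC[C@]12C[C@@]1(C)CC=CC2=O | intermediate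
11 | methyl (3S)-5-[(6S)-6-(iodomethyl)-6-methyl-2-(trimethylsilyloxy)cyclohexa-1,3-dien-1-yl]-3-methylpentanoate | COC(=O)C[C@@H](C)CCC1=C(O[Si](C)(C)C)C=CC[C@]1(C)CI | intermediate
12 | methyl (3S)-5-[(6S)-6-(iodomethyl)-6-methyl-2-oxocyclohex-3-en-1-yl]-3-methylpentanoate (both epimers at ring C1) | COC(=O)C[C@@H](C)CCC1C(=O)C=CC[C@]1(C)CI | intermediate
13 | 3-methylbut-2-enal | CC(C)=CC=O | starting material
14 | 3-methylbut-2-ene-1,1-diyl diacetate | CC(C)=CC(OC(C)=O)OC(C)=O | intermediate
15 | alkylzinc iodide of 12 (C–ZnI in place of C–I) | COC(=O)C[C@@H](C)CCC1C(=O)C=CC[C@]1(C)C[Zn]I | intermediate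
16 | methyl (3S)-5-[6-(2-acetoxy-4-methylpent-3-en-1-yl)-6-methyl-2-oxocyclohex-3-en-1-yl]-3-methylpentanoate (quaternary centre as in 12; acetate carbon and ring C1 as mixtures) | COC(=O)C[C@@H](C)CCC1C(=O)C=CC[C@]1(C)CC(OC(C)=O)C=C(C)C | intermediate
17 | lithium 2,5,7-trien-8-olate of 18 (extended dienolate, 10β-methyl) | COC(=O)C[C@@H](C)CCC1C([O-])=CC=C2C(C)(C)C=CC[C@]12C.[Li+] | intermediate
18 | methyl (13S)-8-oxo-17-norlabda-2,5-dien-15-oate (10β-methyl; both C9 epimers) | COC(=O)C[C@@H](C)CCC1C(=O)CC=C2C(C)(C)C=CC[C@]12C | intermediate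
19 | methyl (13S)-8-oxo-17-norlabda-2,6-dien-15-oate (5α-H, 10β-methyl; both C9 epimers) | COC(=O)C[C@@H](C)CCC1C(=O)C=C[C@H]2C(C)(C)C=CC[C@]12C | intermediate
20 | lithium 6,8-dien-8-olate of 19 (cross-conjugated enolate, C8=C9) | COC(=O)C[C@@H](C)CCC1=C([O-])C=C[C@H]2C(C)(C)C=CC[C@]12C.[Li+] | intermediate
21 | methyl (5α,9α,10β,13S)-8-oxo-17-norlabda-2,6-dien-15-oate | COC(=O)C[C@@H](C)CC[C@H]1C(=O)C=C[C@H]2C(C)(C)C=CC[C@]12C | intermediate
22 | methyl (13S)-2α,3α-dihydroxy-8-oxo-17-norlabd-6-en-15-oate | COC(=O)C[C@@H](C)CC[C@H]1C(=O)C=C[C@H]2C(C)(C)[C@H](O)[C@H](O)C[C@]12C | intermediate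
23 | methyl (13S)-2α,3α-(isopropylidenedioxy)-8-oxo-17-norlabd-6-en-15-oate | COC(=O)C[C@@H](C)CC[C@H]1C(=O)C=C[C@H]2C(C)(C)[C@@H]3OC(C)(C)O[C@@H]3C[C@]12C | intermediate
24 | lithium 7-en-8-olate of the 6,7-dihydro ketone from 23 | COC(=O)C[C@@H](C)CC[C@H]1C([O-])=CC[C@H]2C(C)(C)[C@@H]3OC(C)(C)O[C@@H]3C[C@]12C.[Li+] | intermediate
25 | methyl (13S)-2α,3α-(isopropylidenedioxy)-8-(trifluoromethanesulfonyloxy)-17-norlabd-7-en-15-oate | COC(=O)C[C@@H](C)CC[C@H]1C(OS(=O)(=O)C(F)(F)F)=CC[C@H]2C(C)(C)[C@@H]3OC(C)(C)O[C@@H]3C[C@]12C | intermediate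
26 | methyl (13S)-2α,3α-(isopropylidenedioxy)labd-7-en-15-oate | COC(=O)C[C@@H](C)CC[C@H]1C(C)=CC[C@H]2C(C)(C)[C@@H]3OC(C)(C)O[C@@H]3C[C@]12C | intermediate
27 | methyl (13S)-2α,3α-dihydroxylabd-7-en-15-oate = methyl (3S)-5-[(1S,4aR,6S,7R,8aR)-6,7-dihydroxy-2,5,5,8a-tetramethyl-1,4,4a,5,6,7,8,8a-octahydronaphthalen-1-yl]-3-methylpentanoate | COC(=O)C[C@@H](C)CC[C@H]1C(C)=CC[C@H]2C(C)(C)[C@H](O)[C@H](O)C[C@]12C | target

**Totals**

Total step count: 16. Longest linear sequence: 15 steps (steps 1–7 and 9–16; step 8 is a one-step branch).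

**Three steps most likely to fail**

1. Step 9 (Proposed new method). The second allylic substitution may not take place at the hindered gem-dimethyl terminus; the π-allyl intermediate may instead lose a β-hydrogen to give a diene, or the first coupling may be followed by a second intermolecular alkylation. Fallback with known reactions, from 12 back to 18: 12 is silylated (TBSOTf, Et3N) to the extended silyl dienol ether methyl (3S)-5-[(6S)-2-(tert-butyldimethylsilyloxy)-6-(iodomethyl)-6-methylcyclohexa-2,4-dien-1-yl]-3-methylpentanoate F1. Zinc insertion and Negishi coupling with (Z)-triethyl[(4-iodo-2-methylbut-3-en-2-yl)oxy]silane (Pd(PPh3)4) then give the (Z)-allylic silyl ether F2. BF3·OEt2 at −78 °C ionises the tertiary allylic ether, and the siloxydiene closes ring A through C5 (intramolecular vinylogous Mukaiyama-type alkylation, expected cis-fused) to give methyl (13S)-8-oxo-17-nor-5β-labda-2,6-dien-15-oate F3. Deconjugation (LiHMDS, cat. t-BuOH, then AcOH at −78 °C) converts F3 into 18.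

2. Step 10. Protonation of the dienol at C5 may occur partly from the β-face, or the ring fusion may equilibrate under the acid. Fallback from 18 back to 19: hydrogen-atom-transfer hydrogenation (Mn(dpm)3, PhSiH3, t-BuOOH, i-PrOH) reduces the trisubstituted Δ5 olefin through the tertiary C5 radical with hydrogen delivered on the α-face and leaves the 1,2-disubstituted Δ2 olefin, giving the trans-fused ketone methyl (13S)-8-oxo-17-norlabd-2-en-15-oate F4. Kinetic enolisation toward C7 (LiHMDS, TMSCl, −78 °C) gives the silyl enol ether methyl (13S)-8-(trimethylsilyloxy)-17-norlabda-2,7-dien-15-oate F5, and Saegusa–Ito oxidation (Pd(OAc)2, MeCN) returns 19.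

3. Step 14. 1,2-Reduction of the hindered enone may compete with conjugate hydride delivery. Fallback from 23 back to 25: RhCl(PPh3)3-catalysed 1,4-hydrosilylation with Et3SiH gives the silyl enol ether methyl (13S)-2α,3α-(isopropylidenedioxy)-8-(triethylsilyloxy)-17-norlabd-7-en-15-oate F6, which is converted into 25 with CsF and PhNTf2 in DME.

**Further compounds**

F1 | step 9 | methyl (3S)-5-[(6S)-2-(tert-butyldimethylsilyloxy)-6-(iodomethyl)-6-methylcyclohexa-2,4-dien-1-yl]-3-methylpentanoate | COC(=O)C[C@@H](C)CCC1C(O[Si](C)(C)C(C)(C)C)=CC=C[C@]1(C)CI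
F2 | step 9 | methyl (3S)-5-[2-(tert-butyldimethylsilyloxy)-6-methyl-6-[(2Z)-4-methyl-4-(triethylsilyloxy)pent-2-en-1-yl]cyclohexa-2,4-dien-1-yl]-3-methylpentanoate (quaternary centre as in 12) | COC(=O)C[C@@H](C)CCC1C(O[Si](C)(C)C(C)(C)C)=CC=C[C@]1(C)C/C=C\C(C)(C)O[Si](CC)(CC)CC
F3 | step 9 | methyl (13S)-8-oxo-17-nor-5β-labda-2,6-dien-15-oate (cis-fused, 10β-methyl; C9 epimers) | COC(=O)C[C@@H](C)CCC1C(=O)C=C[C@@H]2C(C)(C)C=CC[C@]12C
F4 | step 10 | methyl (13S)-8-oxo-17-norlabd-2-en-15-oate (5α-H, 10β-methyl; C9 epimers) | COC(=O)C[C@@H](C)CCC1C(=O)CC[C@H]2C(C)(C)C=CC[C@]12C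
F5 | step 10 | methyl (13S)-8-(trimethylsilyloxy)-17-norlabda-2,7-dien-15-oate (5α-H; C9 epimers) | COC(=O)C[C@@H](C)CCC1C(O[Si](C)(C)C)=CC[C@H]2C(C)(C)C=CC[C@]12C
F6 | step 14 | methyl (13S)-2α,3α-(isopropylidenedioxy)-8-(triethylsilyloxy)-17-norlabd-7-en-15-oate | COC(=O)C[C@@H](C)CC[C@H]1C(O[Si](CC)(CC)CC)=CC[C@H]2C(C)(C)[C@@H]3OC(C)(C)O[C@@H]3C[C@]12C
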